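**Retrosynthetic overview**
- The target is a 3,3''-biflavanone. Both pyranone rings are opened at O1–C2 and O1''–C2'' (two C–O bonds, intramolecular oxa-Michael), which exposes a 2,3-bis(arylidene)-1,4-diketone (bichalcone).
- The two arylidene C=C bonds come from 4-(benzyloxy)benzaldehyde and a 1,4-bis(2-hydroxyaryl)butane-1,4-dione. Condensation and both C–O ring closures are run as one domino that also sets all four stereocentres.
- The 1,4-diketone comes from oxidative enolate homocoupling of commercial 4'-benzyloxy-2'-hydroxyacetophenone, so the C3–C3'' bond is made before any stereocentre exists.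
- Ring order: the two A rings and two B rings are bought; the two pyranone rings (ring C and ring C'') are formed last, in the same flask; the benzyl ethers are then removed by hydrogenolysis.

Assumption: the SMILES decodes to (2S,3R,2''R,3''S) with both rings 2,3-trans; the two halves are mirror images, so the target is the achiral meso diastereomer and the task is relative (diastereo)control only.

**Step 1**
Reactants: 1 1-[4-(benzyloxy)-2-hydroxyphenyl]ethan-1-one (two molecules per product)
Product: 3 1,4-bis[4-(benzyloxy)-2-hydroxyphenyl]butane-1,4-dione, via dilithium phenolate-enolate 2 (not isolated)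
Conditions: LiN(SiMe3)2 (2.2 equiv), THF, −78 → 0 °C; CuCl2 (1.1 equiv) in DMF, −78 °C → rt; 1 M HCl work-up
Reagents that add atoms: none
Why: Double deprotonation gives the phenolate-enolate 2; divalent copper oxidizes the electron-rich enolate carbon rather than the acyl-deactivated phenolate, and the α-keto radicals dimerize to the symmetrical 1,4-diketone (Saegusa-type oxidative enolate homocoupling); no stereocentre is formed.

**Step 2**
Reactants: 3 1,4-bis[4-(benzyloxy)-2-hydroxyphenyl]butane-1,4-dione; 4 4-(benzyloxy)benzaldehyde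
Product: 8 (2S,3R)-7-(benzyloxy)-3-{(2R,3S)-7-(benzyloxy)-2-[4-(benzyloxy)phenyl]-4-oxochroman-3-yl}-2-[4-(benzyloxy)phenyl]chroman-4-one (meso tetrabenzyl ether), via mono-enone 5 (not isolated), via mono-flavanone 6 (not isolated), via flavanone-enone 7 (not isolated)
Conditions: 4 (2.5 equiv), pyrrolidine (2.0 equiv), AcOH (1.0 equiv), n-PrOH (0.3 M), 90 °C, 36 h; cool to 20 °C over 12 h with seeding, age slurry 24 h, filter
Reagents that add atoms: none
Why: Proposed new method: a fourfold amine-mediated domino in which pyrrolidine activates 4 as its iminium ion, the chelated enol of each ArCO–CH2 unit adds (Mannich) and loses pyrrolidine to give the (E)-enone, and the ortho-phenol closes 6-endo-trig by oxa-Michael addition to form each O1–C2 bond; because C3 enolization and E1cB ring opening at C2 remain reversible under the amine, all four stereocentres are set thermodynamically (2,3-trans diequatorial in each ring; across C3–C3'' the heterochiral pairing is expected to be modestly preferred because its centrosymmetric anti conformer opposes the two C=O dipoles and avoids a gauche C2/C2'' contact), and the sparingly soluble meso isomer is expected to be drained from the equilibrium by crystallization (crystallization-induced diastereomer transformation); the closest known reaction types are the pyrrolidine-mediated one-pot aldol condensation/oxa-Michael synthesis of flavanones from 2'-hydroxyacetophenones (Kabbe-type condensation) and the base-mediated double oxa-Michael closure of preformed bichalcones, neither shown as a double annulation on a 1,4-diketone nor coupled to a meso-selective crystallization.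

**Step 3**
Reactants: 8 (2S,3R)-7-(benzyloxy)-3-{(2R,3S)-7-(benzyloxy)-2-[4-(benzyloxy)phenyl]-4-oxochroman-3-yl}-2-[4-(benzyloxy)phenyl]chroman-4-one
Product: 9 (2S,3R)-7-hydroxy-3-[(2R,3S)-7-hydroxy-2-(4-hydroxyphenyl)-4-oxochroman-3-yl]-2-(4-hydroxyphenyl)chroman-4-one (meso; CNP0231820.1)
Conditions: H2 (1 atm), 10% Pd/C, THF–MeOH (3:1), rt, 2–4 h
Reagents that add atoms: none
Why: Catalytic hydrogenolysis of the four aryl benzyl ethers is neutral, so the pyranone rings cannot reopen at C2 and C3 cannot enolize; the meso trans,trans configuration from step 2 is carried unchanged into the target, and a short run at 1 atm spares the aryl ketones and the benzylic C2–O bonds.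

**Compound list**
1 | 1-[4-(benzyloxy)-2-hydroxyphenyl]ethan-1-one (4'-benzyloxy-2'-hydroxyacetophenone) | CC(=O)c1ccc(OCc2ccccc2)cc1O | starting material
2 | dilithium 5-(benzyloxy)-2-(1-oxidoethenyl)phenolate (dianion of 1) | [Li+].[Li+].C=C([O-])c1ccc(OCc2ccccc2)cc1[O-] | intermediate (not isolated)
3 | 1,4-bis[4-(benzyloxy)-2-hydroxyphenyl]butane-1,4-dione | O=C(CCC(=O)c1ccc(OCc2ccccc2)cc1O)c1ccc(OCc2ccccc2)cc1O | intermediate
4 | 4-(benzyloxy)benzaldehyde | O=Cc1ccc(OCc2ccccc2)cc1 | starting material
5 | (E)-2-[4-(benzyloxy)benzylidene]-1,4-bis[4-(benzyloxy)-2-hydroxyphenyl]butane-1,4-dione (mono-enone) | O=C(C/C(=C\c1ccc(OCc2ccccc2)cc1)C(=O)c1ccc(OCc2ccccc2)cc1O)c1ccc(OCc2ccccc2)cc1O | intermediate (not isolated)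
6 | trans-7-(benzyloxy)-2-[4-(benzyloxy)phenyl]-3-{2-[4-(benzyloxy)-2-hydroxyphenyl]-2-oxoethyl}chroman-4-one (mono-flavanone; racemic, the 2S,3R enantiomer drawn) | O=C1c2ccc(OCc3ccccc3)cc2O[C@H](c2ccc(OCc3ccccc3)cc2)[C@H]1CC(=O)c1ccc(OCc2ccccc2)cc1O | intermediate (not isolated)
7 | trans-7-(benzyloxy)-2-[4-(benzyloxy)phenyl]-3-{(E)-1-[4-(benzyloxy)-2-hydroxybenzoyl]-2-[4-(benzyloxy)phenyl]ethenyl}chroman-4-one (flavanone-enone; racemic, the 2S,3R enantiomer drawn) | O=C1c2ccc(OCc3ccccc3)cc2O[C@H](c2ccc(OCc3ccccc3)cc2)[C@H]1/C(=C\c1ccc(OCc2ccccc2)cc1)C(=O)c1ccc(OCc2ccccc2)cc1O | intermediate (not isolated)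
8 | (2S,3R)-7-(benzyloxy)-3-{(2R,3S)-7-(benzyloxy)-2-[4-(benzyloxy)phenyl]-4-oxochroman-3-yl}-2-[4-(benzyloxy)phenyl]chroman-4-one (meso) | O=C1c2ccc(OCc3ccccc3)cc2O[C@H](c2ccc(OCc3ccccc3)cc2)[C@H]1[C@@H]1C(=O)c2ccc(OCc3ccccc3)cc2O[C@H]1c1ccc(OCc2ccccc2)cc1 | intermediate
9 | (2S,3R)-7-hydroxy-3-[(2R,3S)-7-hydroxy-2-(4-hydroxyphenyl)-4-oxochroman-3-yl]-2-(4-hydroxyphenyl)chroman-4-one (meso) | O=C1c2ccc(O)cc2O[C@H](c2ccc(O)cc2)[C@H]1[C@@H]1C(=O)c2ccc(O)cc2O[C@H]1c1ccc(O)cc1 | target

**Totals**
Total step count: 3. Longest linear sequence: 3 steps (1 → 3 → 8 → 9).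

**Steps most likely to fail, with fallbacks**

Step 2 (the proposed new domino; highest risk). Three failure modes are foreseen:
- the second, more hindered condensation may stall at 6;
- mono-enone 5 may drift by double-bond migration to the 2-ene-1,4-dione or a furan before it cyclizes;
- the meso isomer may not be the one that crystallizes, in which case the filtrate (dl and cis isomers) would need a further base equilibration (DBU) and recrystallization.

The fallback uses known chemistry only; it sets out from 3 and comes back at 8.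
- The two chelated phenols of 3 are capped with MOMCl (NaH, DMF, 0 °C) to give 1,4-bis[4-(benzyloxy)-2-(methoxymethoxy)phenyl]butane-1,4-dione F4.
- Classical Claisen–Schmidt condensation with 4 (KOH, EtOH–THF, rt) gives the bichalcone (2E,3E)-2,3-bis[4-(benzyloxy)benzylidene]-1,4-bis[4-(benzyloxy)-2-(methoxymethoxy)phenyl]butane-1,4-dione F5.
- 3 M HCl in MeOH–THF (40 °C) frees the phenols to give (2E,3E)-2,3-bis[4-(benzyloxy)benzylidene]-1,4-bis[4-(benzyloxy)-2-hydroxyphenyl]butane-1,4-dione F6.
- NaOAc in refluxing EtOH closes both rings by the established double oxa-Michael addition of 2'-hydroxychalcones, giving 8 together with its dl trans,trans diastereomer.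
- 8 is separated by crystallization or chromatography (meso shows one peak on a chiral HPLC column, the dl pair two), and the dl material is returned to the NaOAc equilibration.

Step 1. The copper oxidant may attack the phenolate (ring coupling, quinoid by-products) or chlorinate the α-carbon, after which the phenolate would close to a benzofuran-3-one. The fallback replaces oxidative coupling by polar enolate alkylation; it sets out from 1 and comes back at 3.
- Benzylation of 1 (BnBr, K2CO3, DMF, 60 °C) gives 1-[2,4-bis(benzyloxy)phenyl]ethan-1-one F1.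
- Part of it is α-brominated (CuBr2, EtOAc–CHCl3, reflux) to 2-bromo-1-[2,4-bis(benzyloxy)phenyl]ethan-1-one F2.
- The lithium enolate of F1 (LiN(SiMe3)2, THF, −78 °C) is alkylated with F2 to give 1,4-bis[2,4-bis(benzyloxy)phenyl]butane-1,4-dione F3.
- MgBr2·OEt2 (toluene–Et2O, 80 °C) removes only the two benzyl ethers ortho to the carbonyls (chelation-directed cleavage) and returns 3.

Step 3. Over-reduction is possible (hydrogenolysis of the benzylic C2–O bonds to a dihydrochalcone, or ketone reduction), and the reaction may stall because 8 is poorly soluble. The fallback removes the benzyl groups before any ring exists and ends with an acid-labile group; it sets out from 3 and comes back at 9.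
- Hydrogenolysis of 3 (H2, 10% Pd/C, EtOAc–MeOH, rt) gives 1,4-bis(2,4-dihydroxyphenyl)butane-1,4-dione F7.
- MOMCl (2.2 equiv) with K2CO3 in acetone etherifies only the non-chelated 4-hydroxyls, giving 1,4-bis[2-hydroxy-4-(methoxymethoxy)phenyl]butane-1,4-dione F8.
- The step 2 annulation with commercial 4-(methoxymethoxy)benzaldehyde (COCOc1ccc(C=O)cc1) gives (2S,3R)-7-(methoxymethoxy)-3-{(2R,3S)-7-(methoxymethoxy)-2-[4-(methoxymethoxy)phenyl]-4-oxochroman-3-yl}-2-[4-(methoxymethoxy)phenyl]chroman-4-one F9.
- 3 M HCl in MeOH–THF (40 °C) removes the four MOM groups and gives 9.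
- Protic acid does not reopen the pyranone rings, and because the meso/dl identity resides in C2/C2'', any C3 enolization simply returns to the trans arrangement.

**Further compounds**
F1 | step 1 | 1-[2,4-bis(benzyloxy)phenyl]ethan-1-one | CC(=O)c1ccc(OCc2ccccc2)cc1OCc1ccccc1
F2 | step 1 | 2-bromo-1-[2,4-bis(benzyloxy)phenyl]ethan-1-one | O=C(CBr)c1ccc(OCc2ccccc2)cc1OCc1ccccc1
F3 | step 1 | 1,4-bis[2,4-bis(benzyloxy)phenyl]butane-1,4-dione | O=C(CCC(=O)c1ccc(OCc2ccccc2)cc1OCc1ccccc1)c1ccc(OCc2ccccc2)cc1OCc1ccccc1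
F4 | step 2 | 1,4-bis[4-(benzyloxy)-2-(methoxymethoxy)phenyl]butane-1,4-dione | O=C(CCC(=O)c1ccc(OCc2ccccc2)cc1OCOC)c1ccc(OCc2ccccc2)cc1OCOC
F5 | step 2 | (2E,3E)-2,3-bis[4-(benzyloxy)benzylidene]-1,4-bis[4-(benzyloxy)-2-(methoxymethoxy)phenyl]butane-1,4-dione | O=C(c1ccc(OCc2ccccc2)cc1OCOC)/C(=C/c1ccc(OCc2ccccc2)cc1)C(=C/c1ccc(OCc2ccccc2)cc1)\C(=O)c1ccc(OCc2ccccc2)cc1OCOC
F6 | step 2 | (2E,3E)-2,3-bis[4-(benzyloxy)benzylidene]-1,4-bis[4-(benzyloxy)-2-hydroxyphenyl]butane-1,4-dione | O=C(c1ccc(OCc2ccccc2)cc1O)/C(=C/c1ccc(OCc2ccccc2)cc1)C(=C/c1ccc(OCc2ccccc2)cc1)\C(=O)c1ccc(OCc2ccccc2)cc1O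
F7 | step 3 | 1,4-bis(2,4-dihydroxyphenyl)butane-1,4-dione | O=C(CCC(=O)c1ccc(O)cc1O)c1ccc(O)cc1O
F8 | step 3 | 1,4-bis[2-hydroxy-4-(methoxymethoxy)phenyl]butane-1,4-dione | O=C(CCC(=O)c1ccc(OCOC)cc1O)c1ccc(OCOC)cc1O
F9 | step 3 | (2S,3R)-7-(methoxymethoxy)-3-{(2R,3S)-7-(methoxymethoxy)-2-[4-(methoxymethoxy)phenyl]-4-oxochroman-3-yl}-2-[4-(methoxymethoxy)phenyl]chroman-4-one (meso) | O=C1c2ccc(OCOC)cc2O[C@H](c2ccc(OCOC)cc2)[C@H]1[C@@H]1C(=O)c2ccc(OCOC)cc2O[C@H]1c1ccc(OCOC)cc1
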